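The easy step is the last one: target, once made, meets starting material and is lost to side product, at a rate that goes with c(starting material) and c(target).

    starting material + enzyme ⇌ starting complex (K1 = 29 M⁻¹, k1 = 1.4 × 10⁷ M⁻¹ h⁻¹)
    second substrate + starting complex ⇌ ternary complex (K2 = 170 M⁻¹, k2 = 3.2 × 10⁷ M⁻¹ h⁻¹)
    ternary complex → enzyme + target (k3 = 4200 h⁻¹)
    starting material + target → side product (k4 = 53 M⁻¹ h⁻¹)

in all of them: second substrate 0.0130 M; enzyme 1.0 µM; time 5.0 h

|  | starting material |
|---|---|
| birch | 4.0 × 10⁻⁴ M |
| larch | 0.0012 M |
| ash | 0.0030 M |
| oak | 0.010 M |
| alder | 0.030 M |

- [target] at the end for birch, larch, ash, oak, alder, in this order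
- the shape of the row from first to last (rises all the way / falls all the way / falls, then rises / hardly changes / rises, then falls)

- percent here means starting material units held: one side product counts as two
- "hardly changes" means that all values lie within two and a half points (for a concentration: within two and a half percent of the largest)
- run time (birch): 5.0 h

The first two lines are bindings. The complexes fall apart at 4.83 × 10⁵ h⁻¹ and 1.88 × 10⁵ h⁻¹, faster than the ternary complex goes on at 4200 h⁻¹, so I hold both bindings at equilibrium. Free and bound enzyme then stand level at c(starting material) = 0.0107 M, with second substrate as charged.

Well below that, the third line makes target in proportion to c(starting material). This is a pseudo-first-order step with rate constant 0.269 h⁻¹, so a lean flask converts a share 74.0% of its charge in 5.0 h.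

But the last line also goes with c(starting material), so that factor cancels between making and losing. I call 0.00508 M the balance level: the c(target) at which making equals losing with second substrate as charged, before division by one plus c(starting material) over the level-standing concentration above.

So I solve both ends and join them. The lean end gives the converted charge, the rich end gives the balance level at the charge, and I take the lesser in each flask, in the order birch, larch, ash, oak, alder: 2.96 × 10⁻⁴ M, 8.88 × 10⁻⁴ M, 0.00222 M, 0.00263 M, 0.00134 M. My estimated row rises, stands highest at oak, then falls. I expect ash and oak to land lower than these estimates.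

The forecast gives 2.740 × 10⁻⁴ M, 7.300 × 10⁻⁴ M, 0.00144 M, 0.00208 M, 0.00116 M, rises, then falls, in its words “Target therefore peaks near oak, then falls”.

The simulation gives 2.74 × 10⁻⁴ M, 7.34 × 10⁻⁴ M, 0.00144 M, 0.00213 M, 0.00117 M, rises, then falls.

In alder at the end, 54% of the starting material and 42% of the second substrate are left, and the balance level reckoned with those amounts is 0.00113 M, beside a target of 0.00117 M. In birch at the end, the same reckoning with 27% and 98% left gives 0.00492 M, far more than the target of 2.74 × 10⁻⁴ M.

The constants used here were chosen freely; the rest is arithmetic.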